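## Retrosynthetic overview

1. Locants for each bicyclic half (primes for the other half): O1, C2 (CMe2), C3 (C=O), C4, C5, C6 (quaternary, CH3), C7 (O–CH), C8, C9, C10 (CH3, OAc), C11 (CH), C12 (bridge CH2). The halves are epimeric at C10, so the target is not C2-symmetric; the two acetates are disconnected last.
2. Enabling feature: each 2,2-dimethyloxepan-3-one ring (O1, C2, C3, C4, C5, C6, C7) is a 2,2-dimethyl-3(2H)-furanone (O1, C2, C3, C4, C7) with the C5–C6 olefin inserted into its C4=C7 bond. Furanone carbon C7 already carries O1 and is tethered through four carbons (C8–C11) to the 2-propenyl carbon C6.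
3. Key disconnection: C6–C7 and C4–C5 (and the primed pair) by a twofold intramolecular [2+2] photocycloaddition of an open-chain bis-furanone. Ring order: both cyclohexanes (with their cyclobutanes) first, then both oxepanes by opening the cyclobutanes at C4–C7.
4. The bis-furanone comes from a dialdehyde and two 2-methylbut-3-yn-2-ol units; the dialdehyde from a C26 tetraene by cleaving its two trisubstituted olefins; the tetraene from a C12–C12' sp3–sp3 coupling of two C13 halves.
5. The halves come from nerol (Z) and geraniol (E): the same Sharpless epoxidation and C11 opening by a 2-propenyl cuprate give the same C11 but opposite C10 configurations.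

Key step: step 14

Remark on the chemistry: the target is read as (6S,7S,10R,11S) in the half with the axial C10 acetate (cis to the C6 methyl) and (6'S,7'S,10'S,11'S) in the other half; geraniol, nerol, prop-1-en-2-ylmagnesium bromide and 2-methylbut-3-yn-2-ol are taken as commercial.

## Route

Step 1
Reactants: 1 geraniol
Product: 2 (2S,3S)-2,3-epoxygeraniol
Conditions: Ti(OiPr)4 (5 mol%), L-(+)-diethyl tartrate (6 mol%), t-BuOOH, 4 Å MS, CH2Cl2, −20 °C
Reagents that add atoms: tert-butyl hydroperoxide, CC(C)(C)OO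
Why: Sharpless asymmetric epoxidation of the E-allylic alcohol, in which the L-(+)-tartrate complex delivers oxygen to the face that gives the (2S,3S)-epoxide, fixing C10' and pre-setting C11'.

Step 2
Reactants: 2 (2S,3S)-2,3-epoxygeraniol; 3 prop-1-en-2-ylmagnesium bromide
Product: 4 (2R,3S)-3,7-dimethyl-2-(prop-1-en-2-yl)oct-6-ene-1,3-diol
Conditions: 3 (3 equiv), CuI (10 mol%), THF, −30 → 0 °C; aq. NH4Cl
Reagents that add atoms: none
Why: Copper-catalysed SN2 opening of the 2,3-epoxy alcohol at C2, the only epoxide carbon that is not fully substituted, proceeds with inversion (C11' set) and leaves the tertiary alcohol at C10'.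

Step 3
Reactants: 4 (2R,3S)-diol
Product: 5 (2R,3S)-3-hydroxy-3,7-dimethyl-2-(prop-1-en-2-yl)oct-6-en-1-yl 4-methylbenzenesulfonate
Conditions: TsCl (1.1 equiv), pyridine, CH2Cl2, 0 °C
Reagents that add atoms: 4-methylbenzenesulfonyl chloride, Cc1ccc(cc1)S(Cl)(=O)=O
Why: Sulfonylation discriminates the primary from the hindered tertiary hydroxyl (selective monotosylation of a 1,3-diol).

Step 4
Reactants: 5 monotosylate
Product: 6 (2R,3S)-3-(tert-butyldimethylsilyloxy)-3,7-dimethyl-2-(prop-1-en-2-yl)oct-6-en-1-yl 4-methylbenzenesulfonate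
Conditions: TBSOTf, 2,6-lutidine, CH2Cl2, −78 → 0 °C
Reagents that add atoms: tert-butyldimethylsilyl trifluoromethanesulfonate, CC(C)(C)[Si](C)(C)OS(=O)(=O)C(F)(F)F
Why: A silyl triflate with a hindered pyridine base silylates tertiary alcohols, and the tertiary TBS ether is chosen to survive every step up to step 16.

Step 5
Reactants: 7 nerol
Product: 8 (2S,3R)-2,3-epoxynerol
Conditions: Ti(OiPr)4 (5 mol%), L-(+)-diethyl tartrate (6 mol%), t-BuOOH, 4 Å MS, CH2Cl2, −20 °C
Reagents that add atoms: tert-butyl hydroperoxide, CC(C)(C)OO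
Why: The same Sharpless asymmetric epoxidation on the Z-isomer gives the same configuration at C2 (later C11) but, because the two C3 substituents are exchanged, the opposite one at C3 (later C10).

Step 6
Reactants: 8 (2S,3R)-2,3-epoxynerol; 3 prop-1-en-2-ylmagnesium bromide
Product: 9 (2R,3R)-3,7-dimethyl-2-(prop-1-en-2-yl)oct-6-ene-1,3-diol
Conditions: 3 (3 equiv), CuI (10 mol%), THF, −30 → 0 °C; aq. NH4Cl
Reagents that add atoms: none
Why: Copper-catalysed SN2 opening at C2 with inversion as in step 2 sets C11 with the same absolute sense as C11'.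

Step 7
Reactants: 9 (2R,3R)-diol
Product: 10 (2S,3R)-1-iodo-3,7-dimethyl-2-(prop-1-en-2-yl)oct-6-en-3-ol
Conditions: I2, PPh3, imidazole, CH2Cl2, 0 °C
Reagents that add atoms: iodine, II
Why: Appel-type iodination converts only the primary alcohol and touches no stereocentre.

Step 8
Reactants: 10 iodo alcohol
Product: 11 tert-butyl{[(2S,3R)-1-iodo-3,7-dimethyl-2-(prop-1-en-2-yl)oct-6-en-3-yl]oxy}dimethylsilane
Conditions: TBSOTf, 2,6-lutidine, CH2Cl2, −78 → 0 °C
Reagents that add atoms: tert-butyldimethylsilyl trifluoromethanesulfonate, CC(C)(C)[Si](C)(C)OS(=O)(=O)C(F)(F)F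
Why: Silylation of the tertiary alcohol as in step 4.

Step 9
Reactants: 11 silyl ether iodide; 6 silyl ether tosylate
Product: 14 (6R,7S,10S,11S)-6,11-bis(tert-butyldimethylsilyloxy)-2,6,11,15-tetramethyl-7,10-di(prop-1-en-2-yl)hexadeca-2,14-diene, via alkyllithium 12 (not isolated), via alkylmagnesium bromide 13 (not isolated)
Conditions: 11, t-BuLi (2.1 equiv), Et2O/pentane, −78 °C; MgBr2·OEt2, −78 → 0 °C; then 6, Li2CuCl4 (5 mol%), THF, 0 °C → rt
Reagents that add atoms: none
Why: Lithium–iodine exchange and transmetalation give a primary alkyl Grignard reagent that displaces the primary tosylate under copper catalysis (sp3–sp3 Grignard cross-coupling), forming C12–C12' without touching a stereocentre, and the tosylate partner rules out halogen–metal scrambling between the two halves.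

Step 10
Reactants: 14 C26 tetraene
Product: 16 (4R,5S,8S,9S)-4,9-bis(tert-butyldimethylsilyloxy)-4,9-dimethyl-5,8-di(prop-1-en-2-yl)dodecanedial, via bis-epoxide 15 (not isolated)
Conditions: mCPBA (2.1 equiv), NaHCO3, CH2Cl2, −20 °C; then H5IO6, THF/H2O, 0 °C
Reagents that add atoms: 3-chloroperoxybenzoic acid, O=C(OO)c1cccc(Cl)c1
Why: The two electron-rich trisubstituted olefins should be epoxidised much faster than the hindered 1,1-disubstituted 2-propenyl groups, and periodic acid cleaves the trisubstituted epoxides to the aldehydes with loss of acetone.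

Step 11
Reactants: 16 dialdehyde; 17 2-methylbut-3-yn-2-ol
Product: 19 (8R,9S,12S,13S)-8,13-bis(tert-butyldimethylsilyloxy)-2,8,13,19-tetramethyl-9,12-di(prop-1-en-2-yl)icosa-3,17-diyne-2,5,16,19-tetraol (mixture of C5/C16 epimers), via dilithiated alkynol 18 (not isolated)
Conditions: 17 (2.6 equiv), n-BuLi (5.2 equiv), THF, −78 → 0 °C; then 16, −78 °C; aq. NH4Cl
Reagents that add atoms: none
Why: 1,2-Addition of the lithium acetylide to both aldehydes gives carbinol centres that are oxidised in step 12, so their configuration is irrelevant.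

Step 12
Reactants: 19 tetraol
Product: 20 (8R,9S,12S,13S)-8,13-bis(tert-butyldimethylsilyloxy)-2,19-dihydroxy-2,8,13,19-tetramethyl-9,12-di(prop-1-en-2-yl)icosa-3,17-diyne-5,16-dione
Conditions: Dess–Martin periodinane (2.5 equiv), NaHCO3, CH2Cl2, 0 °C → rt
Reagents that add atoms: none
Why: Dess–Martin oxidation converts the secondary propargylic alcohols to ynones, while the tertiary alcohols cannot be oxidised.

Step 13
Reactants: 20 bis-ynone
Product: 22 5,5'-[(3R,4S,7S,8S)-3,8-bis(tert-butyldimethylsilyloxy)-3,8-dimethyl-4,7-di(prop-1-en-2-yl)decane-1,10-diyl]bis[2,2-dimethylfuran-3(2H)-one], via bis-enaminone 21 (not isolated)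
Conditions: Et2NH, EtOH, rt; then AcOH/H2O, THF, rt
Reagents that add atoms: water, O
Why: Conjugate addition of the amine to each γ-hydroxy ynone gives a β-enaminone (a masked 1,3-diketone) whose acidic hydrolysis and cyclodehydration through the tertiary hydroxyl is the classical route to 2,2-dimethyl-3(2H)-furanones.

Step 14
Reactants: 22 bis-furanone
Product: 23 hexacyclic bis-photoadduct (4R,6S,7R,10R,11S and 4'R,6'S,7'R,10'S,11'S): at each end a cyclohexane (C6–C11) cis-fused at C6–C7 to a cyclobutane (C4 C5 C6 C7) that is cis-fused at C4–C7 to the 2,2-dimethyldihydrofuran-3-one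
Conditions: hν (350 nm lamps, Pyrex), degassed MeCN (2 mM), 0 °C
Reagents that add atoms: none
Why: Excitation of the two 3(2H)-furanone (β-alkoxyenone) chromophores and intersystem crossing should give triplet enones that add stepwise to the tethered 2-propenyl groups through 1,4-biradicals, C7 bonding to C6 and then C4 to C5 (the same at the primed end); the closest known reaction type is the intramolecular enone–olefin [2+2] photocycloaddition of vinylogous esters that opens De Mayo-type ring expansions. Each cyclohexane closes in the 6-exo-trig mode at the inner olefin carbon (straight, head-to-tail adduct; a crossed 1,7-closure would need a seven-membered ring and a bridged bicyclo[4.1.1] skeleton), and each cyclobutane closes by 4-exo collapse of the biradical, necessarily cis-fused to both the six- and the five-membered ring. C7 and C4 are therefore fixed relative to C6 by ring strain alone, and C7 becomes trigonal again in step 15. The one selectivity that has to be won is the π-face of each 2-propenyl group (C6 relative to C11): the furanone can only reach the face that carries its own tether (C10), and in the rotamer with C11–H eclipsing the C=CH2 bond (least allylic strain) the bridge carbon C12 lies on the far face, exo to the new cyclobutane and cis to the C6 methyl as in the target; this is an expectation from the allylic-strain model, not a secured outcome, and is treated as a main risk below. Chemoselectivity is secured by the substrate, since the furanones are the only chromophores above 300 nm and the 2-propenyl groups the only olefins, and high dilution should keep the two ends from reacting with each other.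

Step 15
Reactants: 23 bis-photoadduct
Product: 25 bis-TBS ether of the (6S,7S,10R,11S,6'S,7'S,10'S,11'S)-tetracyclic bis-oxepanone diol, via bis(silyl enol ether) 24 (not isolated)
Conditions: TMSOTf (3 equiv), Et3SiH (10 equiv), CH2Cl2, −78 → −30 °C; then 1 M HCl, THF, 0 °C
Reagents that add atoms: none
Why: Proposed new method: O-silylation of the C3 carbonyl should turn each alkoxycyclobutyl ketone into a push–pull cyclobutane that opens heterolytically at C4–C7, with ring oxygen O1 pushing, the silyloxycarbenium pulling and the cyclobutane strain released, to a silyl enol ether and a seven-membered oxocarbenium ion; the ring holds C5 in the plane of the C7=O1 unit, so the C6 methyl is axial and Et3SiH should attack anti to it (trans ring fusion, C7–H set), and hydrolysis returns the C3 ketone; the closest known reaction types are the Lewis-acid ring opening of 2-alkoxycyclobutyl carbonyl compounds, the retro-aldol half of the De Mayo reaction and the silane reduction of cyclic oxocarbenium ions.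

Step 16
Reactants: 25 bis-TBS ether
Product: 26 (6S,7S,10R,11S,6'S,7'S,10'S,11'S)-tetracyclic bis-oxepanone 10,10'-diol
Conditions: HF·pyridine, THF, 0 °C → rt
Reagents that add atoms: none
Why: Fluoride-assisted cleavage of the hindered tertiary silyl ethers leaves ketones, ethers and all stereocentres untouched.

Step 17
Reactants: 26 diol
Product: 27 target bis-acetate (CNP0325605.1)
Conditions: Ac2O, Sc(OTf)3 (5 mol%), MeCN, −20 °C
Reagents that add atoms: acetic anhydride, CC(=O)OC(C)=O
Why: Sc(OTf)3-catalysed acylation with acetic anhydride esterifies hindered tertiary alcohols at low temperature with retention, without ionising them.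

## Compound list

1 | geraniol, (2E)-3,7-dimethylocta-2,6-dien-1-ol | CC(C)=CCC/C(C)=C/CO | starting material
2 | (2S,3S)-2,3-epoxygeraniol, [(2S,3S)-3-methyl-3-(4-methylpent-3-en-1-yl)oxiran-2-yl]methanol | OC[C@@H]1O[C@@]1(C)CCC=C(C)C | intermediate
3 | prop-1-en-2-ylmagnesium bromide | CC(=C)[Mg]Br | starting material
4 | (2R,3S)-3,7-dimethyl-2-(prop-1-en-2-yl)oct-6-ene-1,3-diol | OC[C@@H](C(C)=C)[C@@](C)(O)CCC=C(C)C | intermediate
5 | (2R,3S)-3-hydroxy-3,7-dimethyl-2-(prop-1-en-2-yl)oct-6-en-1-yl 4-methylbenzenesulfonate | Cc1ccc(cc1)S(=O)(=O)OC[C@@H](C(C)=C)[C@@](C)(O)CCC=C(C)C | intermediate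
6 | (2R,3S)-3-(tert-butyldimethylsilyloxy)-3,7-dimethyl-2-(prop-1-en-2-yl)oct-6-en-1-yl 4-methylbenzenesulfonate | Cc1ccc(cc1)S(=O)(=O)OC[C@@H](C(C)=C)[C@@](C)(O[Si](C)(C)C(C)(C)C)CCC=C(C)C | intermediate
7 | nerol, (2Z)-3,7-dimethylocta-2,6-dien-1-ol | CC(C)=CCC/C(C)=C\CO | starting material
8 | (2S,3R)-2,3-epoxynerol | OC[C@@H]1O[C@]1(C)CCC=C(C)C | intermediate
9 | (2R,3R)-3,7-dimethyl-2-(prop-1-en-2-yl)oct-6-ene-1,3-diol | OC[C@@H](C(C)=C)[C@](C)(O)CCC=C(C)C | intermediate
10 | (2S,3R)-1-iodo-3,7-dimethyl-2-(prop-1-en-2-yl)oct-6-en-3-ol | IC[C@@H](C(C)=C)[C@](C)(O)CCC=C(C)C | intermediate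
11 | tert-butyl{[(2S,3R)-1-iodo-3,7-dimethyl-2-(prop-1-en-2-yl)oct-6-en-3-yl]oxy}dimethylsilane | IC[C@@H](C(C)=C)[C@](C)(O[Si](C)(C)C(C)(C)C)CCC=C(C)C | intermediate
12 | alkyllithium from 11 (C–I replaced by C–Li) | [Li]C[C@@H](C(C)=C)[C@](C)(O[Si](C)(C)C(C)(C)C)CCC=C(C)C | intermediate (not isolated)
13 | alkylmagnesium bromide from 12 | Br[Mg]C[C@@H](C(C)=C)[C@](C)(O[Si](C)(C)C(C)(C)C)CCC=C(C)C | intermediate (not isolated)
14 | (6R,7S,10S,11S)-6,11-bis(tert-butyldimethylsilyloxy)-2,6,11,15-tetramethyl-7,10-di(prop-1-en-2-yl)hexadeca-2,14-diene | CC(C)=CCC[C@@](C)(O[Si](C)(C)C(C)(C)C)[C@H](C(C)=C)CC[C@@H](C(C)=C)[C@@](C)(O[Si](C)(C)C(C)(C)C)CCC=C(C)C | intermediate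
15 | bis(2,2-dimethyloxirane) from 14 (mixture of epoxide epimers) | CC1(C)OC1CC[C@@](C)(O[Si](C)(C)C(C)(C)C)[C@H](C(C)=C)CC[C@@H](C(C)=C)[C@@](C)(O[Si](C)(C)C(C)(C)C)CCC1OC1(C)C | intermediate (not isolated)
16 | (4R,5S,8S,9S)-4,9-bis(tert-butyldimethylsilyloxy)-4,9-dimethyl-5,8-di(prop-1-en-2-yl)dodecanedial | O=CCC[C@@](C)(O[Si](C)(C)C(C)(C)C)[C@H](C(C)=C)CC[C@@H](C(C)=C)[C@@](C)(O[Si](C)(C)C(C)(C)C)CCC=O | intermediate
17 | 2-methylbut-3-yn-2-ol | CC(C)(O)C#C | starting material
18 | dilithium derivative of 17 (lithium acetylide, lithium alkoxide) | [Li]C#CC(C)(C)O[Li] | intermediate (not isolated)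
19 | (8R,9S,12S,13S)-8,13-bis(tert-butyldimethylsilyloxy)-2,8,13,19-tetramethyl-9,12-di(prop-1-en-2-yl)icosa-3,17-diyne-2,5,16,19-tetraol (C5/C16 epimers) | CC(C)(O)C#CC(O)CC[C@@](C)(O[Si](C)(C)C(C)(C)C)[C@H](C(C)=C)CC[C@@H](C(C)=C)[C@@](C)(O[Si](C)(C)C(C)(C)C)CCC(O)C#CC(C)(C)O | intermediate
20 | (8R,9S,12S,13S)-8,13-bis(tert-butyldimethylsilyloxy)-2,19-dihydroxy-2,8,13,19-tetramethyl-9,12-di(prop-1-en-2-yl)icosa-3,17-diyne-5,16-dione | CC(C)(O)C#CC(=O)CC[C@@](C)(O[Si](C)(C)C(C)(C)C)[C@H](C(C)=C)CC[C@@H](C(C)=C)[C@@](C)(O[Si](C)(C)C(C)(C)C)CCC(=O)C#CC(C)(C)O | intermediate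
21 | bis(β-diethylamino enone) from 20 (E,E expected; geometry without consequence) | CCN(CC)/C(=C/C(=O)CC[C@@](C)(O[Si](C)(C)C(C)(C)C)[C@H](C(C)=C)CC[C@@H](C(C)=C)[C@@](C)(O[Si](C)(C)C(C)(C)C)CCC(=O)/C=C(/N(CC)CC)C(C)(C)O)C(C)(C)O | intermediate (not isolated)
22 | 5,5'-[(3R,4S,7S,8S)-3,8-bis(tert-butyldimethylsilyloxy)-3,8-dimethyl-4,7-di(prop-1-en-2-yl)decane-1,10-diyl]bis[2,2-dimethylfuran-3(2H)-one] | CC1(C)OC(=CC1=O)CC[C@@](C)(O[Si](C)(C)C(C)(C)C)[C@H](C(C)=C)CC[C@@H](C(C)=C)[C@@](C)(O[Si](C)(C)C(C)(C)C)CCC1=CC(=O)C(C)(C)O1 | intermediate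
23 | hexacyclic bis-photoadduct, two 6-4-5 tricycles joined by the C12–C12' bridge, (4R,6S,7R,10R,11S) and (4'R,6'S,7'R,10'S,11'S) | CC1(C)O[C@@]23CC[C@@](C)(O[Si](C)(C)C(C)(C)C)[C@@H](CC[C@@H]4[C@@](C)(O[Si](C)(C)C(C)(C)C)CC[C@@]56OC(C)(C)C(=O)[C@@H]5C[C@@]46C)[C@]2(C)C[C@H]3C1=O | intermediate
24 | bis(trimethylsilyl enol ether) of 25 (C3=C4 and C3'=C4') | CC(C)(C)[Si](C)(C)O[C@]1(C)CC[C@@H]2OC(C)(C)C(O[Si](C)(C)C)=CC[C@@]2(C)[C@@H]1CC[C@H]1[C@]2(C)CC=C(O[Si](C)(C)C)C(C)(C)O[C@H]2CC[C@]1(C)O[Si](C)(C)C(C)(C)C | intermediate (not isolated)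
25 | 10,10'-bis-O-TBS ether of the (6S,7S,10R,11S,6'S,7'S,10'S,11'S)-bis-oxepanone diol | CC(C)(C)[Si](C)(C)O[C@]1(C)CC[C@@H]2OC(C)(C)C(=O)CC[C@@]2(C)[C@@H]1CC[C@H]1[C@]2(C)CCC(=O)C(C)(C)O[C@H]2CC[C@]1(C)O[Si](C)(C)C(C)(C)C | intermediate
26 | (6S,7S,10R,11S,6'S,7'S,10'S,11'S)-bis-oxepanone 10,10'-diol | O[C@]1(C)CC[C@@H]2OC(C)(C)C(=O)CC[C@@]2(C)[C@@H]1CC[C@H]1[C@]2(C)CCC(=O)C(C)(C)O[C@H]2CC[C@]1(C)O | intermediate
27 | CNP0325605.1, the 10,10'-diacetate | CC(=O)O[C@]1(C)CC[C@@H]2OC(C)(C)C(=O)CC[C@@]2(C)[C@@H]1CC[C@H]1[C@]2(C)CCC(=O)C(C)(C)O[C@H]2CC[C@]1(C)OC(C)=O | target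

## Step count and main risks

Total step count: 17. Longest linear sequence: 13 steps (nerol 7 through steps 5–8, then steps 9–17 to 27; the geraniol branch, steps 1–4, runs in parallel).

**Risk 1, step 15 (the proposed new method).** The C4–C7 bond lies almost in the plane of the five-membered ring, so it overlaps poorly with both the carbonyl π-system and the O1 lone pair. Heterolysis may therefore be slow, and reclosure of the zwitterion or ionisation of the tertiary silyl ethers may compete with hydride capture.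

The fallback uses known chemistry only; it sets out from dialdehyde 16 and comes back at 25. Commercial 3-hydroxy-3-methylbutan-2-one would be silylated (TMSCl, imidazole) to 3-methyl-3-(trimethylsilyloxy)butan-2-one F1. Its lithium enolate (LDA, THF, −78 °C) would add to both aldehydes of 16 to give the bis-aldol F2, and Dess–Martin oxidation would give the bis(1,3-diketone) F3. Irradiation of the enol form (De Mayo reaction) would form the C6–C7 and C4–C5 bonds through the bis-cyclobutanol F4, which is not isolated and undergoes retro-aldol cleavage in the flask to the bis(1,5-diketone) F5 (C7 ketone in the new cyclohexanone). Reductive etherification of the tertiary silyl ethers onto the C7 ketones (TMSOTf, Et3SiH, CH2Cl2, −78 °C) would close both oxepanes through the same oxocarbenium ions and give 25.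

**Risk 2, step 14.** The π-facial selectivity at the 2-propenyl groups rests only on an acyclic allylic-strain preference, so C6 may form on the wrong face relative to C11. This is most likely at the primed end, where the product carries syn-diaxial methyl groups at C6' and C10'. Biradical reversion or crossed closure may also lower the efficiency of the six-ring closure.

The fallback sets out from tetraene 14 and comes back at 25. Ring-closing metathesis of each prenyl/2-propenyl pair (second-generation Grubbs catalyst, toluene, 60 °C, loss of 2-methylpropene) would close the cyclohexenes by forming C6=C7 and give the bis-cyclohexene F6. Hydroboration–oxidation (BH3·THF; NaOH, H2O2) would give the bis-cyclohexanol F7 and Dess–Martin oxidation the bis-cyclohexanone F8. A thermodynamic Michael addition (KOt-Bu cat., t-BuOH) to 4-methyl-4-(trimethylsilyloxy)pent-1-en-3-one F9, made from F1 by α-methylenation with paraformaldehyde and N-methylanilinium trifluoroacetate, should build the quaternary C6 with the new chain anti to the C11 substituent. This is the sense known from Robinson annulations of 2,3-dialkylcyclohexanones, and it gives the bis(1,5-diketone) F5, which is closed to 25 by the reductive etherification described above.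

**Risk 3, step 9.** Displacement at a β-branched primary carbon flanked by a fully substituted carbon may be slow, so reduction or elimination of the Grignard reagent and homocoupling may take over.

The fallback sets out from iodide 11 and tosylate 6 and comes back at 14. Iodide 11 would be converted with PhSO2Na (DMF, 60 °C) into the phenyl sulfone F10. Its α-sulfonyl carbanion (n-BuLi, THF/HMPA, −78 °C) would be alkylated with tosylate 6 (NaI cat.) to the coupled sulfone F11. Reductive desulfonylation (lithium naphthalenide, THF, −78 °C) would give 14.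

Further compounds
F1 | step 15 | 3-methyl-3-(trimethylsilyloxy)butan-2-one | CC(=O)C(C)(C)O[Si](C)(C)C
F2 | step 15 | bis-aldol from 16 and F1 (carbinol epimers) | C[Si](C)(C)OC(C)(C)C(=O)CC(O)CC[C@@](C)(O[Si](C)(C)C(C)(C)C)[C@H](C(C)=C)CC[C@@H](C(C)=C)[C@@](C)(O[Si](C)(C)C(C)(C)C)CCC(O)CC(=O)C(C)(C)O[Si](C)(C)C
F3 | step 15 | bis(1,3-diketone), drawn in the keto form | C[Si](C)(C)OC(C)(C)C(=O)CC(=O)CC[C@@](C)(O[Si](C)(C)C(C)(C)C)[C@H](C(C)=C)CC[C@@H](C(C)=C)[C@@](C)(O[Si](C)(C)C(C)(C)C)CCC(=O)CC(=O)C(C)(C)O[Si](C)(C)C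
F4 | step 15 | bis-cyclobutanol De Mayo photoadduct (not isolated; C4 epimers) | O[C@@]12CC[C@@](C)(O[Si](C)(C)C(C)(C)C)[C@@H](CC[C@@H]3[C@@](C)(O[Si](C)(C)C(C)(C)C)CC[C@@]4(O)C(C(=O)C(C)(C)O[Si](C)(C)C)C[C@@]34C)[C@]1(C)CC2C(=O)C(C)(C)O[Si](C)(C)C
F5 | step 15 | bis(1,5-diketone): two 2-methyl-2-(4-methyl-3-oxo-4-trimethylsilyloxypentyl)cyclohexanones joined by the C12–C12' bridge | O=C1CC[C@@](C)(O[Si](C)(C)C(C)(C)C)[C@@H](CC[C@@H]2[C@@](C)(O[Si](C)(C)C(C)(C)C)CCC(=O)[C@@]2(C)CCC(=O)C(C)(C)O[Si](C)(C)C)[C@]1(C)CCC(=O)C(C)(C)O[Si](C)(C)C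
F6 | step 14 | bis-cyclohexene from ring-closing metathesis of 14 | CC1=CCC[C@@](C)(O[Si](C)(C)C(C)(C)C)[C@H]1CC[C@H]1C(C)=CCC[C@]1(C)O[Si](C)(C)C(C)(C)C
F7 | step 14 | bis-cyclohexanol (C6/C7 configuration not carried forward) | CC1C(O)CC[C@@](C)(O[Si](C)(C)C(C)(C)C)[C@H]1CC[C@H]1C(C)C(O)CC[C@]1(C)O[Si](C)(C)C(C)(C)C
F8 | step 14 | bis-cyclohexanone (C6 epimerisable) | CC1C(=O)CC[C@@](C)(O[Si](C)(C)C(C)(C)C)[C@H]1CC[C@H]1C(C)C(=O)CC[C@]1(C)O[Si](C)(C)C(C)(C)C
F9 | step 14 | 4-methyl-4-(trimethylsilyloxy)pent-1-en-3-one | C=CC(=O)C(C)(C)O[Si](C)(C)C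
F10 | step 9 | phenyl sulfone from 11 | O=S(=O)(C[C@@H](C(C)=C)[C@](C)(O[Si](C)(C)C(C)(C)C)CCC=C(C)C)c1ccccc1
F11 | step 9 | coupled sulfone (14 carrying PhSO2 at C12; epimers at that carbon) | CC(C)=CCC[C@@](C)(O[Si](C)(C)C(C)(C)C)[C@H](C(C)=C)C(C[C@@H](C(C)=C)[C@@](C)(O[Si](C)(C)C(C)(C)C)CCC=C(C)C)S(=O)(=O)c1ccccc1
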